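**Plan**

1. Target numbering used throughout: lactone ring A is O1–C7(=O)–C8–C10(Ar)–C11(Me)–C6(OMe); carbocycle ring B is C6–C5=C4(allyl)–C9(=O)–C8–C10–C11; Ar = 3,4,5-trimethoxyphenyl.
2. Enabling feature: C4=C5 is the only C=C of ring B and lies between the ketal bridgehead C6 and C9, so ring B can be closed by metathesis between a vinyl group on C6 and an alkenyl arm on C8 held cis on ring A.
3. Retrosynthetic cuts, in order: C4–allyl (Stille), C4–I, C9 carbinol to ketone, C4=C5 (ring-closing metathesis), C8–C9 (aldol with acrolein, so C9 carries its oxygen from the start), C6–O1 (lactonising transketalisation), C6–C5 (acetylide addition), C11–CH3 (enolate methylation), C10–Ar (rhodium-catalysed conjugate addition).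
4. Forward order: a scaffold δ-lactone carries C10 and C11, is opened at its carbonyl (the future C6) by an acetylide, the C7 acid is unveiled, ring A is closed at C6–O1, and ring B is closed last across ring A.
5. Stereochemistry: C10 from the (S)-BINAP/rhodium addition; C11 and C8 from lactone-enolate reactions anti to the aryl group; C6 from acid equilibration of the acyl ketal with separation and recycling (step 7), after which only the cis epimer can bridge.

Key step: step 10

Assumption: the (S)-BINAP/rhodium catalyst is taken to give the (S)-lactone 3, by analogy with its known sense on 2-cyclohexenone; if the sense proved opposite, (R)-BINAP would be used.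

**Route**

Step 1
Reactants: 1 5,6-dihydro-2H-pyran-2-one; 2 (3,4,5-trimethoxyphenyl)boronic acid
Product: 3 (S)-4-(3,4,5-trimethoxyphenyl)tetrahydro-2H-pyran-2-one
Conditions: Rh(acac)(C2H4)2 (3 mol%), (S)-BINAP (3.3 mol%), 2 (2.5 equiv), dioxane/H2O 10:1, 100 °C
Reagents that add atoms: none
Why: Rhodium-catalysed asymmetric 1,4-addition of an arylboronic acid (Hayashi–Miyaura reaction) is established for this unsaturated δ-lactone class: the aryl–rhodium species inserts the C=C bond from the face selected by (S)-BINAP and water protonates the rhodium enolate, which sets C10.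

Step 2
Reactants: 3
Product: 5 (3R,4S)-3-methyl-4-(3,4,5-trimethoxyphenyl)tetrahydro-2H-pyran-2-one, via lithium enolate 4 (not isolated)
Conditions: LiN(iPr)2 (1.05 equiv), THF, −78 °C; MeI, −78 to −40 °C
Reagents that add atoms: iodomethane, CI
Why: Enolate alkylation of a 4-substituted δ-lactone: iodomethane should approach the half-chair enolate on the face opposite the neighbouring C10 aryl group, giving the 3,4-trans lactone and setting C11.

Step 3
Reactants: 5; 6 lithium (trimethylsilyl)acetylide
Product: 7 (3R,4S)-3-methyl-4-(3,4,5-trimethoxyphenyl)-2-[(trimethylsilyl)ethynyl]tetrahydro-2H-pyran-2-ol (anomeric mixture)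
Conditions: 6 (1.3 equiv, commercial THF solution), THF, −78 °C; AcOH quench at −78 °C
Reagents that add atoms: none
Why: 1,2-Addition of an alkynyllithium to a lactone halts at the tetrahedral lithium hemiketal alkoxide at −78 °C, so one alkynyl group is delivered to the future C6; the anomeric configuration is irrelevant because C6 becomes planar again in step 4.

Step 4
Reactants: 7
Product: 8 (3S,4R)-4-methyl-5-oxo-3-(3,4,5-trimethoxyphenyl)-7-(trimethylsilyl)hept-6-ynoic acid
Conditions: TEMPO (20 mol%), PhI(OAc)2 (2.5 equiv), MeCN/pH 7 phosphate buffer 1:1, rt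
Reagents that add atoms: water, O
Why: Oxoammonium-mediated (TEMPO/PhI(OAc)2) oxidation of a primary alcohol to the acid: the tertiary hemiketal cannot itself be oxidised, so 7 should drain through its open-chain hydroxy ynone tautomer, while the silylalkyne and aryl ethers are inert.

Step 5
Reactants: 8
Product: 9 methyl (3S,4R)-5,5-dimethoxy-4-methyl-3-(3,4,5-trimethoxyphenyl)-7-(trimethylsilyl)hept-6-ynoate
Conditions: HC(OMe)3 (6 equiv), MeOH, camphorsulfonic acid (10 mol%), 0 °C to rt
Reagents that add atoms: trimethyl orthoformate, COC(OC)OC; methanol, CO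
Why: Acid-catalysed ketalisation with an orthoformate as dehydrating agent, accompanied by Fischer esterification, should give one fully protected product; the silyl cap disfavours conjugate addition of methanol and the low temperature limits enolisation towards C11.

Step 6
Reactants: 9
Product: 11 (4S,5R)-6-ethynyl-6-methoxy-5-methyl-4-(3,4,5-trimethoxyphenyl)tetrahydro-2H-pyran-2-one (mixture of C6 epimers), via ketal acid 10 (not isolated)
Conditions: LiOH·H2O (3 equiv), THF/MeOH/H2O 3:1:1, rt; 1 M HCl to pH 4 at 0 °C, extraction; camphorsulfonic acid (5 mol%), 4 Å MS, toluene, rt; Et3N quench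
Reagents that add atoms: lithium hydroxide, [Li+].[OH-]
Why: Hydroxide saponifies the ester and cleaves the alkynyl C–Si bond, and the freed acid then displaces one methoxy group of the propargylic ketal through the methoxy-oxocarbenium ion (acid-catalysed lactonising transketalisation, 6-exo closure), which should close ring A as both C6 epimers because the planar cation can be captured on either face.

Step 7
Reactants: 11
Product: 12 (4S,5R,6S)-6-ethynyl-6-methoxy-5-methyl-4-(3,4,5-trimethoxyphenyl)tetrahydro-2H-pyran-2-one
Conditions: camphorsulfonic acid (10 mol%), 4 Å MS, toluene, 40 °C; Et3N quench; chromatography on Et3N-deactivated SiO2, (6R) fractions resubmitted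
Reagents that add atoms: none
Why: Acid-catalysed anomerisation of an acyl ketal: reversible heterolysis of the C6–O1 bond to the carboxylic acid and the methoxy-oxocarbenium ion interconverts the two epimers without a strong bias being expected (a slim ethynyl group against the weak anomeric preference of an acyl ketal for axial methoxy), so the (6S) epimer 12, with ethynyl cis to the C11 methyl group, is removed by chromatography and the remaining (6R) material is returned to the same conditions until it is used up.

Step 8
Reactants: 12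
Product: 13 (4S,5R,6R)-6-ethenyl-6-methoxy-5-methyl-4-(3,4,5-trimethoxyphenyl)tetrahydro-2H-pyran-2-one
Conditions: H2 (1 atm), Pd/CaCO3 poisoned with Pb(OAc)2 (Lindlar catalyst), quinoline, EtOAc, rt
Reagents that add atoms: none
Why: Lindlar semihydrogenation of a terminal alkyne stops at the alkene on the quinoline-poisoned catalyst, and the neutral conditions leave the acid-labile acyl ketal and its C6 configuration untouched (the descriptor changes only because vinyl ranks below C5 of the ring).

Step 9
Reactants: 13; 14 acrolein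
Product: 16 (3R,4R,5R,6R)-6-ethenyl-3-(1-hydroxyprop-2-en-1-yl)-6-methoxy-5-methyl-4-(3,4,5-trimethoxyphenyl)tetrahydro-2H-pyran-2-one (both carbinol epimers), via lithium enolate 15 (not isolated)
Conditions: LiN(SiMe3)2 (1.1 equiv), THF, −78 °C; 14 (1.5 equiv), −78 °C; AcOH quench at −78 °C
Reagents that add atoms: none
Why: Aldol addition of a lithium lactone enolate to acrolein (1,2-addition at −78 °C): the aldehyde should approach C8 on the face opposite the adjacent C10 aryl group, placing the new arm trans to the aryl and cis to the C6 vinyl group, while the carbinol carbon C9 forms as a mixture that is erased in step 11.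

Step 10
Reactants: 16
Product: 17 (1R,5R,8R,9R)-2-hydroxy-5-methoxy-9-methyl-8-(3,4,5-trimethoxyphenyl)-6-oxabicyclo[3.2.2]non-3-en-7-one (both carbinol epimers)
Conditions: second-generation Grubbs catalyst RuCl2(=CHPh)(PCy3)(SIMes) (10 mol%; SIMes = 1,3-dimesitylimidazolidin-2-ylidene), 1,4-benzoquinone (20 mol%), toluene (2 mM), 80 °C, argon sparge
Reagents that add atoms: none
Why: The ruthenium benzylidene exchanges onto the unhindered terminal alkene of the C8 hydroxyallyl arm, the new alkylidene adds [2+2] to the C6 vinyl group and the metallacyclobutane cycloreverts, releasing ethene and forming C4=C5 (Chauvin mechanism). The closest known reaction type is ring-closing metathesis of cis-1,4-dialkenyl six-membered rings to bridged bicycloalkenes. The seven-membered ring B closes across positions C6 and C8 of ring A, which must adopt a boat with the vinyl group and the arm in the two flagpole-like positions; the ring alkene is necessarily cis. No stereocentre is created: C6 and C8 become bridgeheads and are locked. The step needs intramolecular closure to outrun cross-metathesis and redox isomerisation of the allylic alcohol; the first is secured by the cis relation of the two alkenes on the face opposite the C10 aryl group (only this C6 epimer can bridge) together with high dilution, the second by the benzoquinone additive.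

Step 11
Reactants: 17
Product: 18 (1R,5R,8R,9R)-5-methoxy-9-methyl-8-(3,4,5-trimethoxyphenyl)-6-oxabicyclo[3.2.2]non-3-ene-2,7-dione
Conditions: Dess–Martin periodinane (1.5 equiv), pyridine (3 equiv), CH2Cl2, 0 °C to rt
Reagents that add atoms: none
Why: Dess–Martin oxidation of a secondary allylic alcohol should give the enone from both carbinol epimers, and the resulting β-keto lactone cannot enolise because C8 is a bridgehead, so no stereocentre is at risk.

Step 12
Reactants: 18
Product: 19 (1R,5S,8R,9R)-3-iodo-5-methoxy-9-methyl-8-(3,4,5-trimethoxyphenyl)-6-oxabicyclo[3.2.2]non-3-ene-2,7-dione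
Conditions: I2 (2 equiv), pyridine/CH2Cl2 1:1, DMAP (20 mol%), rt
Reagents that add atoms: iodine, II
Why: α-Iodination of an enone with iodine and pyridine (Johnson iodination) runs by reversible conjugate addition of the amine at C5, iodination of the enolate at C4 and loss of the amine, and tolerates a fully substituted γ-carbon as in 4,4-disubstituted cyclohexenones.

Step 13
Reactants: 19; 20 allyltributylstannane
Product: 21 (1R,5S,8R,9R)-3-allyl-5-methoxy-9-methyl-8-(3,4,5-trimethoxyphenyl)-6-oxabicyclo[3.2.2]non-3-ene-2,7-dione (CNP0298078.1)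
Conditions: Pd2(dba)3 (5 mol%), AsPh3 (20 mol%), CuI (copper monoiodide, 10 mol%), 20 (1.5 equiv), NMP, rt to 50 °C
Reagents that add atoms: none
Why: Stille cross-coupling: zerovalent palladium inserts into the C4–I bond, the allyl group is transferred from tin (assisted by AsPh3 and CuI) and reductive elimination gives the 2-allyl enone under neutral conditions that spare the ketal lactone.

**Compound list**

1 | 5,6-dihydro-2H-pyran-2-one | O=C1C=CCCO1 | starting material
2 | (3,4,5-trimethoxyphenyl)boronic acid | COc1cc(B(O)O)cc(OC)c1OC | starting material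
3 | (S)-4-(3,4,5-trimethoxyphenyl)tetrahydro-2H-pyran-2-one | O=C1OCC[C@H](c2cc(OC)c(OC)c(OC)c2)C1 | intermediate
4 | lithium (4S)-4-(3,4,5-trimethoxyphenyl)-5,6-dihydro-4H-pyran-2-olate (lithium enolate of 3) | [Li+].[O-]C1=C[C@@H](c2cc(OC)c(OC)c(OC)c2)CCO1 | intermediate
5 | (3R,4S)-3-methyl-4-(3,4,5-trimethoxyphenyl)tetrahydro-2H-pyran-2-one | O=C1OCC[C@H](c2cc(OC)c(OC)c(OC)c2)[C@H]1C | intermediate
6 | lithium (trimethylsilyl)acetylide | [Li+].[C-]#C[Si](C)(C)C | starting material
7 | (3R,4S)-3-methyl-4-(3,4,5-trimethoxyphenyl)-2-[(trimethylsilyl)ethynyl]tetrahydro-2H-pyran-2-ol (anomers; ring tautomer of the hydroxy ynone) | C[Si](C)(C)C#CC1(O)OCC[C@H](c2cc(OC)c(OC)c(OC)c2)[C@H]1C | intermediate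
8 | (3S,4R)-4-methyl-5-oxo-3-(3,4,5-trimethoxyphenyl)-7-(trimethylsilyl)hept-6-ynoic acid | OC(=O)C[C@H](c1cc(OC)c(OC)c(OC)c1)[C@H](C(=O)C#C[Si](C)(C)C)C | intermediate
9 | methyl (3S,4R)-5,5-dimethoxy-4-methyl-3-(3,4,5-trimethoxyphenyl)-7-(trimethylsilyl)hept-6-ynoate | COC(=O)C[C@H](c1cc(OC)c(OC)c(OC)c1)[C@H](C(OC)(OC)C#C[Si](C)(C)C)C | intermediate
10 | (3S,4R)-5,5-dimethoxy-4-methyl-3-(3,4,5-trimethoxyphenyl)hept-6-ynoic acid (ketal acid) | OC(=O)C[C@H](c1cc(OC)c(OC)c(OC)c1)[C@H](C(OC)(OC)C#C)C | intermediate
11 | (4S,5R)-6-ethynyl-6-methoxy-5-methyl-4-(3,4,5-trimethoxyphenyl)tetrahydro-2H-pyran-2-one (mixture of C6 epimers) | C#CC1(OC)OC(=O)C[C@H](c2cc(OC)c(OC)c(OC)c2)[C@H]1C | intermediate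
12 | (4S,5R,6S)-6-ethynyl-6-methoxy-5-methyl-4-(3,4,5-trimethoxyphenyl)tetrahydro-2H-pyran-2-one (ethynyl cis to the C5 methyl) | C#C[C@@]1(OC)OC(=O)C[C@H](c2cc(OC)c(OC)c(OC)c2)[C@H]1C | intermediate
13 | (4S,5R,6R)-6-ethenyl-6-methoxy-5-methyl-4-(3,4,5-trimethoxyphenyl)tetrahydro-2H-pyran-2-one | C=C[C@@]1(OC)OC(=O)C[C@H](c2cc(OC)c(OC)c(OC)c2)[C@H]1C | intermediate
14 | acrolein (prop-2-enal) | C=CC=O | starting material
15 | lithium enolate of 13 (deprotonated at C8) | C=C[C@@]1(OC)OC([O-])=C[C@H](c2cc(OC)c(OC)c(OC)c2)[C@H]1C.[Li+] | intermediate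
16 | (3R,4R,5R,6R)-6-ethenyl-3-(1-hydroxyprop-2-en-1-yl)-6-methoxy-5-methyl-4-(3,4,5-trimethoxyphenyl)tetrahydro-2H-pyran-2-one (carbinol epimers) | C=C[C@@]1(OC)OC(=O)[C@@H](C(O)C=C)[C@H](c2cc(OC)c(OC)c(OC)c2)[C@H]1C | intermediate
17 | (1R,5R,8R,9R)-2-hydroxy-5-methoxy-9-methyl-8-(3,4,5-trimethoxyphenyl)-6-oxabicyclo[3.2.2]non-3-en-7-one (carbinol epimers) | C1=C[C@@]2(OC)OC(=O)[C@@H](C1O)[C@H](c1cc(OC)c(OC)c(OC)c1)[C@H]2C | intermediate
18 | (1R,5R,8R,9R)-5-methoxy-9-methyl-8-(3,4,5-trimethoxyphenyl)-6-oxabicyclo[3.2.2]non-3-ene-2,7-dione | C1=C[C@@]2(OC)OC(=O)[C@@H](C1=O)[C@H](c1cc(OC)c(OC)c(OC)c1)[C@H]2C | intermediate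
19 | (1R,5S,8R,9R)-3-iodo-5-methoxy-9-methyl-8-(3,4,5-trimethoxyphenyl)-6-oxabicyclo[3.2.2]non-3-ene-2,7-dione | IC1=C[C@@]2(OC)OC(=O)[C@@H](C1=O)[C@H](c1cc(OC)c(OC)c(OC)c1)[C@H]2C | intermediate
20 | allyltributylstannane | C=CC[Sn](CCCC)(CCCC)CCCC | starting material
21 | (1R,5S,8R,9R)-3-allyl-5-methoxy-9-methyl-8-(3,4,5-trimethoxyphenyl)-6-oxabicyclo[3.2.2]non-3-ene-2,7-dione | C=CCC1=C[C@@]2(OC)OC(=O)[C@@H](C1=O)[C@H](c1cc(OC)c(OC)c(OC)c1)[C@H]2C | target

Total steps: 13. Longest linear sequence: 13 steps (from 1 to 21).

**Steps most likely to fail, with fallbacks**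

Step 7. The acyl-ketal equilibrium may lie on the side of the axial-methoxy (6R) epimer, so that many recycling passes are needed, and prolonged acid may erode C11 through enol-ether formation. The fallback moves the selection into the metathesis and sets out from the unseparated mixture 11. Lindlar hydrogenation should give the vinyl lactones F1 as both C6 epimers. LiN(SiMe3)2 and allyl bromide at −78 °C should then give the 3-allyl lactones F2, with the allyl group anti to the aryl and no free hydroxyl that could capture an oxocarbenium ion. F2 is heated in dilute toluene with the second-generation Grubbs catalyst and camphorsulfonic acid (10 mol%); the acid should epimerise C6 through the ring-opened methoxy-oxocarbenium carboxylic acid and so feed the cis-dialkenyl lactone F3, which alone can close to the bicyclic alkene F4. SeO2 (cat.) with t-BuOOH should then hydroxylate the only allylic methylene of F4 (C9), and the route is rejoined at 17.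

Step 10. Closure onto the neopentyl-type C6 vinyl group may be slow, so that dimerisation through the C8 arm or isomerisation of the allylic alcohol takes over. The fallback makes C4=C5 by an intramolecular Wittig reaction and sets out from 13. C-acylation of its lithium enolate (LiN(SiMe3)2, 2.1 equiv; chloroacetyl chloride, −78 °C) should give the chloroacetyl lactone F5, in which C8 is epimerisable. OsO4 (cat.), NaIO4 and 2,6-lutidine in dioxane/H2O should cleave the vinyl group to the C6 aldehyde F6. PPh3 and then Et3N should convert the chloroketone into the stabilised keto ylide F7, which on warming in toluene condenses with the non-enolisable aldehyde to close ring B. This delivers the enone directly, and the route is rejoined at 18.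

Step 5. Protic acid may enolise the ynone (loss of the C11 configuration) or add methanol to the triple bond before the hindered ketone is ketalised. The fallback bypasses the ketal ester and sets out from 8. Treatment with Me3SiOMe (3 equiv) and catalytic Me3SiOTf in CH2Cl2 at −78 °C (aprotic Noyori-type ketalisation) should let the silylated carboxyl group capture the methoxy-oxocarbenium ion directly, giving the silylalkynyl methoxy lactone F8 as its C6 epimers. Bu4NF buffered with AcOH in THF at 0 °C should then remove the silyl group, and the route is rejoined at 11.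

**Further compounds**

F1 | step 7 | (4S,5R)-6-ethenyl-6-methoxy-5-methyl-4-(3,4,5-trimethoxyphenyl)tetrahydro-2H-pyran-2-one (C6 epimers) | C=CC1(OC)OC(=O)C[C@H](c2cc(OC)c(OC)c(OC)c2)[C@H]1C
F2 | step 7 | (3S,4R,5R)-6-ethenyl-6-methoxy-5-methyl-3-(prop-2-en-1-yl)-4-(3,4,5-trimethoxyphenyl)tetrahydro-2H-pyran-2-one (C6 epimers) | C=CC1(OC)OC(=O)[C@@H](CC=C)[C@H](c2cc(OC)c(OC)c(OC)c2)[C@H]1C
F3 | step 7 | (3S,4R,5R,6R)-6-ethenyl-6-methoxy-5-methyl-3-(prop-2-en-1-yl)-4-(3,4,5-trimethoxyphenyl)tetrahydro-2H-pyran-2-one (cis-dialkenyl epimer of F2) | C=C[C@@]1(OC)OC(=O)[C@@H](CC=C)[C@H](c2cc(OC)c(OC)c(OC)c2)[C@H]1C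
F4 | step 7 | (1S,5R,8R,9R)-5-methoxy-9-methyl-8-(3,4,5-trimethoxyphenyl)-6-oxabicyclo[3.2.2]non-3-en-7-one | C1=C[C@@]2(OC)OC(=O)[C@@H](C1)[C@H](c1cc(OC)c(OC)c(OC)c1)[C@H]2C
F5 | step 10 | (3R,4R,5R,6R)-3-(chloroacetyl)-6-ethenyl-6-methoxy-5-methyl-4-(3,4,5-trimethoxyphenyl)tetrahydro-2H-pyran-2-one | C=C[C@@]1(OC)OC(=O)[C@@H](C(=O)CCl)[C@H](c2cc(OC)c(OC)c(OC)c2)[C@H]1C
F6 | step 10 | C6 aldehyde from F5 (vinyl group replaced by formyl) | O=C[C@@]1(OC)OC(=O)[C@@H](C(=O)CCl)[C@H](c2cc(OC)c(OC)c(OC)c2)[C@H]1C
F7 | step 10 | keto ylide from F6 (chloromethyl replaced by triphenylphosphoranylidenemethyl) | O=C[C@@]1(OC)OC(=O)[C@@H](C(=O)C=P(c2ccccc2)(c2ccccc2)c2ccccc2)[C@H](c2cc(OC)c(OC)c(OC)c2)[C@H]1C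
F8 | step 5 | (4S,5R)-6-methoxy-5-methyl-4-(3,4,5-trimethoxyphenyl)-6-[(trimethylsilyl)ethynyl]tetrahydro-2H-pyran-2-one (C6 epimers) | C[Si](C)(C)C#CC1(OC)OC(=O)C[C@H](c2cc(OC)c(OC)c(OC)c2)[C@H]1C
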